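**Strategy.** The guaiacyl ring of the biaryl is not coupled but built: its four substituted carbons, C3–OMe, C4–OH, C5–aryl (catechol ring B) and the C1 carbon that carries the furofuran, map onto methyl 3-benzyloxy-4-aryl-2-pyranone-6-carboxylate plus the two carbons of 1,1-dimethoxyethylene. One thermal operation forms both ring C–C bonds, expels CO2 and methanol, and delivers the pentasubstituted benzoate with the hindered biaryl bond already in place. The pyranone precursor comes from an aryl methyl ketone by glycolate aldol, dehydration and oxalate annulation. Afterwards the ester carbon becomes the furofuran benzylic carbon (lactone aldol, double etherification) and the aryl bromide of ring B becomes the dihydroflavonol (chromone arylation, enol ether oxidation).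

Key step: step 7

Remark on the chemistry: in step 20 the (S) antipode of the bisphosphine is assumed to deliver the aryl group to the chromone face that gives the 2S flavanone; the sense is to be confirmed on 35 with phenylboronic acid and the (R) ligand used if it is reversed. Compound 21 is bought as the benzyl ether of vanillin.

## Route

Step 1
Reactants: 1 1-(2-hydroxy-3-methoxyphenyl)ethan-1-one
Product: 2 1-(5-bromo-2-hydroxy-3-methoxyphenyl)ethan-1-one
Conditions: NBS, MeCN, 0 °C to rt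
Reagents that add atoms: N-bromosuccinimide, O=C1CCC(=O)N1Br
Why: Electrophilic aromatic bromination should go para to the free phenol (C5), the only activated position that is not blocked, as in the bromination of o-vanillin.

Step 2
Reactants: 2 1-(5-bromo-2-hydroxy-3-methoxyphenyl)ethan-1-one
Product: 3 1-(5-bromo-2,3-dihydroxyphenyl)ethan-1-one
Conditions: BBr3, CH2Cl2, −78 °C to 0 °C; aqueous work-up
Reagents that add atoms: none
Why: Lewis acid cleavage of the aryl methyl ether (BBr3 demethylation) frees the catechol, and the ketone and aryl bromide are inert to it.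

Step 3
Reactants: 3 1-(5-bromo-2,3-dihydroxyphenyl)ethan-1-one
Product: 4 1-[2,3-bis(benzyloxy)-5-bromophenyl]ethan-1-one
Conditions: BnBr, K2CO3, DMF, 60 °C
Reagents that add atoms: benzyl bromide, BrCc1ccccc1
Why: Williamson etherification of both phenols, with warming to bring in the hydroxyl that is hydrogen-bonded to the ketone.

Step 4
Reactants: 4 1-[2,3-bis(benzyloxy)-5-bromophenyl]ethan-1-one; 5 methyl 2-(benzyloxy)acetate
Product: 6 methyl 2-(benzyloxy)-3-[2,3-bis(benzyloxy)-5-bromophenyl]-3-hydroxybutanoate (racemic mixture of diastereomers)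
Conditions: LiN(i-Pr)2, 5, THF, −78 °C; then 4; NH4Cl quench at −78 °C
Reagents that add atoms: none
Why: Aldol addition of the lithium enolate of the glycolate ester to the methyl ketone; both new stereocentres are removed in step 5, so the mixture is used as such.

Step 5
Reactants: 6 methyl 2-(benzyloxy)-3-[2,3-bis(benzyloxy)-5-bromophenyl]-3-hydroxybutanoate
Product: 7 methyl 2-(benzyloxy)-3-[2,3-bis(benzyloxy)-5-bromophenyl]but-2-enoate (E/Z mixture)
Conditions: SOCl2, pyridine, CH2Cl2, 0 °C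
Reagents that add atoms: none
Why: Dehydration of the tertiary benzylic alcohol through its chlorosulfite (E2 with pyridine); alkene geometry does not matter because step 6 passes through a dienolate.

Step 6
Reactants: 7 methyl 2-(benzyloxy)-3-[2,3-bis(benzyloxy)-5-bromophenyl]but-2-enoate; 8 dimethyl oxalate
Product: 10 methyl 3-(benzyloxy)-4-[2,3-bis(benzyloxy)-5-bromophenyl]-2-oxo-2H-pyran-6-carboxylate, via oxalyl dienol diester 9 (not isolated)
Conditions: KOt-Bu, THF, 0 °C to rt; then 1 M HCl work-up and TsOH·H2O (cat.), PhMe, 80 °C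
Reagents that add atoms: none
Why: Under equilibrating alkoxide conditions the dienolate of 7 is acylated by 8 at the γ-methyl carbon (vinylogous Claisen condensation, as with crotonates; α-acylation is reversible because that product cannot be deprotonated), and the oxalyl enol then closes onto the C1 ester by 6-exo-trig acyl substitution to give the 2-pyranone.

Step 7
Reactants: 10 methyl 3-(benzyloxy)-4-[2,3-bis(benzyloxy)-5-bromophenyl]-2-oxo-2H-pyran-6-carboxylate; 11 1,1-dimethoxyethene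
Product: 14 methyl 4-(benzyloxy)-3-[2,3-bis(benzyloxy)-5-bromophenyl]-5-methoxybenzoate, via bicyclic lactone adduct 12 (not isolated), via ketal cyclohexadiene 13 (not isolated)
Conditions: 11 (8 equiv), PhMe, 120 °C, sealed tube
Reagents that add atoms: none
Why: The electron-poor 2-pyranone 10 is the 4π partner and the ketene acetal 11 the electron-rich 2π partner in a polar, asynchronous inverse-electron-demand (4+2) cycloaddition that joins the CH2 of 11 to C6 and the acetal carbon to C3. The bridged lactone 12 then loses CO2 by cycloreversion and the ketal diene 13 loses methanol by 1,2-elimination; the closest known reaction type is the benzannulation of ester-bearing 2-pyranones with 1,1-dimethoxyethylene to aryl methyl ethers. The one new ring, the six-membered carbocycle that becomes the guaiacyl ring, is closed intermolecularly through two C–C bonds, and aromatisation erases the two bridgehead stereocentres of 12, so no stereocentre remains. The step needs regioselectivity (CH2 to C6, not to C3). C6 is the vinylogous acyl terminus of the lactone carbonyl, where the pyranone LUMO is largest, and is flanked only by the ring oxygen and C5–H, whereas C3 carries the donor benzyloxy group at a position of small LUMO coefficient and is screened by the twisted ortho-substituted aryl group on C4, so the leading bond from the unhindered CH2 should form at C6. The 6-ester lowers the LUMO but also pulls towards C3, which is why it is kept as the small methyl ester and the reaction is run thermally without Lewis acid.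

Step 8
Reactants: 14 methyl 4-(benzyloxy)-3-[2,3-bis(benzyloxy)-5-bromophenyl]-5-methoxybenzoate
Product: 15 {4-(benzyloxy)-3-[2,3-bis(benzyloxy)-5-bromophenyl]-5-methoxyphenyl}methanol
Conditions: i-Bu2AlH, CH2Cl2, −78 °C to 0 °C; aq. KNaC4H4O6 work-up
Reagents that add atoms: none
Why: Hydride reduction of the ester to the benzylic alcohol; aryl bromide and benzyl ethers are inert to i-Bu2AlH at low temperature.

Step 9
Reactants: 15 {4-(benzyloxy)-3-[2,3-bis(benzyloxy)-5-bromophenyl]-5-methoxyphenyl}methanol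
Product: 16 4-(benzyloxy)-3-[2,3-bis(benzyloxy)-5-bromophenyl]-5-methoxybenzaldehyde
Conditions: MnO2, CH2Cl2, rt
Reagents that add atoms: none
Why: Manganese dioxide oxidises the benzylic alcohol selectively to the aldehyde without over-oxidation.

Step 10
Reactants: 17 4-(tert-butoxy)-4-oxobutanoic acid; 18 (4S)-4-benzyl-1,3-oxazolidin-2-one
Product: 20 tert-butyl 4-[(4S)-4-benzyl-2-oxo-1,3-oxazolidin-3-yl]-4-oxobutanoate, via mixed pivalic anhydride 19 (not isolated)
Conditions: t-BuCOCl, Et3N, THF, −20 °C; then 18, LiCl, rt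
Reagents that add atoms: none
Why: N-Acylation of the oxazolidinone by the mixed pivalic anhydride (LiCl/Et3N activation), with attack at the unhindered succinyl carbonyl.

Step 11
Reactants: 20 tert-butyl 4-[(4S)-4-benzyl-2-oxo-1,3-oxazolidin-3-yl]-4-oxobutanoate; 21 4-(benzyloxy)-3-methoxybenzaldehyde
Product: 22 tert-butyl (3S)-3-[(S)-[4-(benzyloxy)-3-methoxyphenyl](hydroxy)methyl]-4-[(4S)-4-benzyl-2-oxo-1,3-oxazolidin-3-yl]-4-oxobutanoate
Conditions: n-Bu2BOTf, i-Pr2NEt, CH2Cl2, 0 °C; 21, −78 °C to 0 °C; aq. NaH2PO4/Na2HPO4 (pH 7), MeOH, H2O2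
Reagents that add atoms: none
Why: Evans syn aldol: the Z boron enolate reacts through a chair Zimmerman–Traxler transition state on the face away from the auxiliary benzyl group, which sets C3 (S) and the carbinol carbon (S) together, and the tert-butyl ester keeps the aldolate from lactonising.

Step 12
Reactants: 22 tert-butyl (3S)-3-[(S)-[4-(benzyloxy)-3-methoxyphenyl](hydroxy)methyl]-4-[(4S)-4-benzyl-2-oxo-1,3-oxazolidin-3-yl]-4-oxobutanoate
Product: 23 tert-butyl (3S)-3-[(S)-[4-(benzyloxy)-3-methoxyphenyl]{[tert-butyl(dimethyl)silyl]oxy}methyl]-4-[(4S)-4-benzyl-2-oxo-1,3-oxazolidin-3-yl]-4-oxobutanoate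
Conditions: TBSCl, imidazole, DMF, 40 °C
Reagents that add atoms: tert-butyldimethylsilyl chloride, CC(C)(C)[Si](C)(C)Cl
Why: Silylation protects the secondary benzylic alcohol so that only the primary hydroxyl released in step 13 can lactonise.

Step 13
Reactants: 23 tert-butyl (3S)-3-[(S)-[4-(benzyloxy)-3-methoxyphenyl]{[tert-butyl(dimethyl)silyl]oxy}methyl]-4-[(4S)-4-benzyl-2-oxo-1,3-oxazolidin-3-yl]-4-oxobutanoate
Product: 25 (4R)-4-[(S)-[4-(benzyloxy)-3-methoxyphenyl]{[tert-butyl(dimethyl)silyl]oxy}methyl]oxolan-2-one, via hydroxy tert-butyl ester 24 (not isolated)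
Conditions: LiBH4, MeOH (1 equiv), THF, 0 °C; then PPTS (cat.), PhMe, 70 °C
Reagents that add atoms: none
Why: LiBH4 cleaves the imide reductively to the primary alcohol and releases the auxiliary, and the γ-hydroxy tert-butyl ester lactonises under mild acid catalysis without touching the stereocentres or the benzylic silyl ether.

Step 14
Reactants: 25 (4R)-4-[(S)-[4-(benzyloxy)-3-methoxyphenyl]{[tert-butyl(dimethyl)silyl]oxy}methyl]oxolan-2-one; 16 4-(benzyloxy)-3-[2,3-bis(benzyloxy)-5-bromophenyl]-5-methoxybenzaldehyde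
Product: 26 (3S,4R)-3-[(S)-{4-(benzyloxy)-3-[2,3-bis(benzyloxy)-5-bromophenyl]-5-methoxyphenyl}(hydroxy)methyl]-4-[(S)-[4-(benzyloxy)-3-methoxyphenyl]{[tert-butyl(dimethyl)silyl]oxy}methyl]oxolan-2-one
Conditions: KN(SiMe3)2, THF, −78 °C; then 16; AcOH quench at −78 °C
Reagents that add atoms: none
Why: Aldol addition of the lactone enolate occurs anti to the C4 substituent (sets C3, trans), and the potassium enolate is chosen because it is expected to favour the syn (erythro) carbinol needed here; the minor carbinol epimer is to be removed by chromatography.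

Step 15
Reactants: 26 (3S,4R)-3-[(S)-{4-(benzyloxy)-3-[2,3-bis(benzyloxy)-5-bromophenyl]-5-methoxyphenyl}(hydroxy)methyl]-4-[(S)-[4-(benzyloxy)-3-methoxyphenyl]{[tert-butyl(dimethyl)silyl]oxy}methyl]oxolan-2-one
Product: 28 (2R,3R)-2-[(S)-[4-(benzyloxy)-3-methoxyphenyl](hydroxy)methyl]-3-[(S)-{4-(benzyloxy)-3-[2,3-bis(benzyloxy)-5-bromophenyl]-5-methoxyphenyl}(hydroxy)methyl]butane-1,4-diol, via silyl triol 27 (not isolated)
Conditions: LiBH4, THF, 0 °C to rt; MeOH quench; then n-Bu4NF, THF, rt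
Reagents that add atoms: none
Why: Hydride reduction opens the lactone to the 1,4-diol and fluoride then removes the silyl ether; no stereocentre is affected.

Step 16
Reactants: 28 (2R,3R)-2-[(S)-[4-(benzyloxy)-3-methoxyphenyl](hydroxy)methyl]-3-[(S)-{4-(benzyloxy)-3-[2,3-bis(benzyloxy)-5-bromophenyl]-5-methoxyphenyl}(hydroxy)methyl]butane-1,4-diol
Product: 30 (1S,3aR,4S,6aR)-1-{4-(benzyloxy)-3-[2,3-bis(benzyloxy)-5-bromophenyl]-5-methoxyphenyl}-4-[4-(benzyloxy)-3-methoxyphenyl]tetrahydro-1H,3H-furo[3,4-c]furan, via bis-mesylate 29 (not isolated)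
Conditions: MsCl (2.2 equiv), pyridine, CH2Cl2, 0 °C to rt
Reagents that add atoms: none
Why: Sulfonylation is fastest at the two primary hydroxyls and each benzylic hydroxyl then displaces the mesylate on the other branch (5-exo-tet Williamson closure), so the benzylic C–O bonds are untouched and the two S carbinol centres are carried into the exo,exo furofuran, whose cis ring fusion is fixed by the 2R,3R centres.

Step 17
Reactants: 30 (1S,3aR,4S,6aR)-1-{4-(benzyloxy)-3-[2,3-bis(benzyloxy)-5-bromophenyl]-5-methoxyphenyl}-4-[4-(benzyloxy)-3-methoxyphenyl]tetrahydro-1H,3H-furo[3,4-c]furan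
Product: 31 {3,4-bis(benzyloxy)-5-[2-(benzyloxy)-5-{(1S,3aR,4S,6aR)-4-[4-(benzyloxy)-3-methoxyphenyl]tetrahydro-1H,3H-furo[3,4-c]furan-1-yl}-3-methoxyphenyl]phenyl}boronic acid
Conditions: B(O-i-Pr)3, n-BuLi, THF–PhMe, −78 °C (in situ quench); then aq. NH4Cl
Reagents that add atoms: triisopropyl borate, CC(C)OB(OC(C)C)OC(C)C; water, O
Why: Bromine–lithium exchange in the presence of the borate traps the aryllithium at once, and mild hydrolysis gives the boronic acid; nothing in 30 is acidic or electrophilic enough to compete at −78 °C.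

Step 18
Reactants: 32 1-(2,4,6-trihydroxyphenyl)ethan-1-one
Product: 33 1-[2,4-bis(benzyloxy)-6-hydroxyphenyl]ethan-1-one
Conditions: BnBr (2.1 equiv), K2CO3, DMF, rt
Reagents that add atoms: benzyl bromide, BrCc1ccccc1
Why: Williamson etherification; the hydroxyl hydrogen-bonded to the ketone is the least nucleophilic and is left free with two equivalents of halide.

Step 19
Reactants: 33 1-[2,4-bis(benzyloxy)-6-hydroxyphenyl]ethan-1-one
Product: 35 5,7-bis(benzyloxy)-4H-chromen-4-one, via enaminone 34 (not isolated)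
Conditions: Me2NCH(OMe)2, 95 °C; then conc. HCl, CH2Cl2, 40 °C
Reagents that add atoms: N,N-dimethylformamide dimethyl acetal, COC(OC)N(C)C
Why: Condensation of the methyl ketone with the amide acetal gives the enaminone, and acid closes the pyranone ring by addition of the free ortho phenol and loss of dimethylamine (standard chromone synthesis).

Step 20
Reactants: 31 {3,4-bis(benzyloxy)-5-[2-(benzyloxy)-5-{(1S,3aR,4S,6aR)-4-[4-(benzyloxy)-3-methoxyphenyl]tetrahydro-1H,3H-furo[3,4-c]furan-1-yl}-3-methoxyphenyl]phenyl}boronic acid; 35 5,7-bis(benzyloxy)-4H-chromen-4-one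
Product: 36 (2S)-5,7-bis(benzyloxy)-2-{3,4-bis(benzyloxy)-5-[2-(benzyloxy)-5-{(1S,3aR,4S,6aR)-4-[4-(benzyloxy)-3-methoxyphenyl]tetrahydro-1H,3H-furo[3,4-c]furan-1-yl}-3-methoxyphenyl]phenyl}-2,3-dihydro-4H-chromen-4-one
Conditions: [Rh(OH){(S)-MeO-F12-BIPHEP}]2 (2 mol %), PhMe–H2O (10:1), 25 °C
Reagents that add atoms: none
Why: Rhodium-catalysed asymmetric 1,4-addition of an arylboronic acid to a chromone (Hayashi–Miyaura type): the aryl–rhodium species inserts the C2=C3 bond and the chiral bisphosphine selects the enantiotopic face, setting C2 (S) under catalyst control remote from the furofuran, while base-free conditions avoid ring opening of the flavanone.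

Step 21
Reactants: 36 (2S)-5,7-bis(benzyloxy)-2-{3,4-bis(benzyloxy)-5-[2-(benzyloxy)-5-{(1S,3aR,4S,6aR)-4-[4-(benzyloxy)-3-methoxyphenyl]tetrahydro-1H,3H-furo[3,4-c]furan-1-yl}-3-methoxyphenyl]phenyl}-2,3-dihydro-4H-chromen-4-one
Product: 39 (2R,3R)-5,7-bis(benzyloxy)-2-{3,4-bis(benzyloxy)-5-[2-(benzyloxy)-5-{(1S,3aR,4S,6aR)-4-[4-(benzyloxy)-3-methoxyphenyl]tetrahydro-1H,3H-furo[3,4-c]furan-1-yl}-3-methoxyphenyl]phenyl}-3-hydroxy-2,3-dihydro-4H-chromen-4-one, via silyl enol ether 37 (not isolated), via silyloxy epoxide 38 (not isolated)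
Conditions: LiN(SiMe3)2, Me3SiCl, THF, −78 °C; then dimethyldioxirane, acetone–CH2Cl2, −40 °C; aq. citric acid work-up
Reagents that add atoms: dimethyldioxirane, CC1(C)OO1
Why: Rubottom-type oxidation: in situ silylation traps the C3 enolate before retro-oxa-Michael opening, dimethyldioxirane epoxidises the enol ether on the face anti to the C2 aryl group, and mild acid opens the silyloxy epoxide to the 2,3-trans ketol, setting C3 (R) under substrate control.

Step 22
Reactants: 39 (2R,3R)-5,7-bis(benzyloxy)-2-{3,4-bis(benzyloxy)-5-[2-(benzyloxy)-5-{(1S,3aR,4S,6aR)-4-[4-(benzyloxy)-3-methoxyphenyl]tetrahydro-1H,3H-furo[3,4-c]furan-1-yl}-3-methoxyphenyl]phenyl}-3-hydroxy-2,3-dihydro-4H-chromen-4-one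
Product: 40 (2R,3R)-2-{3,4-dihydroxy-5-[2-hydroxy-5-{(1S,3aR,4S,6aR)-4-(4-hydroxy-3-methoxyphenyl)tetrahydro-1H,3H-furo[3,4-c]furan-1-yl}-3-methoxyphenyl]phenyl}-3,5,7-trihydroxy-2,3-dihydro-4H-chromen-4-one (CNP0226398.1)
Conditions: H2 (1 atm), Pd/C, EtOAc–MeOH, rt
Reagents that add atoms: none
Why: Hydrogenolysis of the six benzyl aryl ethers at atmospheric pressure in a neutral solvent should be faster than cleavage of the benzylic C–O bonds of the furofuran and the chromanone, so the reaction is stopped at complete debenzylation.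

## Compound list

1 | 1-(2-hydroxy-3-methoxyphenyl)ethan-1-one | CC(=O)c1cccc(OC)c1O | starting material
2 | 1-(5-bromo-2-hydroxy-3-methoxyphenyl)ethan-1-one | CC(=O)c1cc(Br)cc(OC)c1O | intermediate
3 | 1-(5-bromo-2,3-dihydroxyphenyl)ethan-1-one | CC(=O)c1cc(Br)cc(O)c1O | intermediate
4 | 1-[2,3-bis(benzyloxy)-5-bromophenyl]ethan-1-one | CC(=O)c1cc(Br)cc(OCc2ccccc2)c1OCc1ccccc1 | intermediate
5 | methyl 2-(benzyloxy)acetate | COC(=O)COCc1ccccc1 | starting material
6 | methyl 2-(benzyloxy)-3-[2,3-bis(benzyloxy)-5-bromophenyl]-3-hydroxybutanoate (racemic diastereomer mixture) | COC(=O)C(OCc1ccccc1)C(C)(O)c1cc(Br)cc(OCc2ccccc2)c1OCc1ccccc1 | intermediate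
7 | methyl 2-(benzyloxy)-3-[2,3-bis(benzyloxy)-5-bromophenyl]but-2-enoate (E/Z mixture) | COC(=O)C(OCc1ccccc1)=C(C)c1cc(Br)cc(OCc2ccccc2)c1OCc1ccccc1 | intermediate
8 | dimethyl oxalate | COC(=O)C(=O)OC | starting material
9 | dimethyl 2-(benzyloxy)-3-[2,3-bis(benzyloxy)-5-bromophenyl]-5-hydroxyhexa-2,4-dienedioate (enol of the 5-oxo diester) | COC(=O)C(O)=CC(c1cc(Br)cc(OCc2ccccc2)c1OCc1ccccc1)=C(OCc1ccccc1)C(=O)OC | intermediate
10 | methyl 3-(benzyloxy)-4-[2,3-bis(benzyloxy)-5-bromophenyl]-2-oxo-2H-pyran-6-carboxylate | O=C1OC(C(=O)OC)=CC(c2cc(Br)cc(OCc3ccccc3)c2OCc2ccccc2)=C1OCc1ccccc1 | intermediate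
11 | 1,1-dimethoxyethene | C=C(OC)OC | starting material
12 | methyl 4-(benzyloxy)-5-[2,3-bis(benzyloxy)-5-bromophenyl]-8,8-dimethoxy-3-oxo-2-oxabicyclo[2.2.2]oct-5-ene-1-carboxylate (racemic) | O=C1OC2(C(=O)OC)CC(OC)(OC)C1(OCc1ccccc1)C(c1cc(Br)cc(OCc3ccccc3)c1OCc1ccccc1)=C2 | intermediate
13 | methyl 4-(benzyloxy)-3-[2,3-bis(benzyloxy)-5-bromophenyl]-5,5-dimethoxycyclohexa-1,3-diene-1-carboxylate | COC(=O)C1=CC(c2cc(Br)cc(OCc3ccccc3)c2OCc2ccccc2)=C(OCc2ccccc2)C(OC)(OC)C1 | intermediate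
14 | methyl 4-(benzyloxy)-3-[2,3-bis(benzyloxy)-5-bromophenyl]-5-methoxybenzoate | COC(=O)c1cc(OC)c(OCc2ccccc2)c(-c2cc(Br)cc(OCc3ccccc3)c2OCc2ccccc2)c1 | intermediate
15 | {4-(benzyloxy)-3-[2,3-bis(benzyloxy)-5-bromophenyl]-5-methoxyphenyl}methanol | OCc1cc(OC)c(OCc2ccccc2)c(-c2cc(Br)cc(OCc3ccccc3)c2OCc2ccccc2)c1 | intermediate
16 | 4-(benzyloxy)-3-[2,3-bis(benzyloxy)-5-bromophenyl]-5-methoxybenzaldehyde | O=Cc1cc(OC)c(OCc2ccccc2)c(-c2cc(Br)cc(OCc3ccccc3)c2OCc2ccccc2)c1 | intermediate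
17 | 4-(tert-butoxy)-4-oxobutanoic acid | CC(C)(C)OC(=O)CCC(=O)O | starting material
18 | (4S)-4-benzyl-1,3-oxazolidin-2-one | O=C1N[C@@H](Cc2ccccc2)CO1 | starting material
19 | 4-(tert-butoxy)-4-oxobutanoic pivalic anhydride | CC(C)(C)OC(=O)CCC(=O)OC(=O)C(C)(C)C | intermediate
20 | tert-butyl 4-[(4S)-4-benzyl-2-oxo-1,3-oxazolidin-3-yl]-4-oxobutanoate | CC(C)(C)OC(=O)CCC(=O)N1[C@@H](Cc2ccccc2)COC1=O | intermediate
21 | 4-(benzyloxy)-3-methoxybenzaldehyde | COc1cc(C=O)ccc1OCc1ccccc1 | starting material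
22 | tert-butyl (3S)-3-[(S)-[4-(benzyloxy)-3-methoxyphenyl](hydroxy)methyl]-4-[(4S)-4-benzyl-2-oxo-1,3-oxazolidin-3-yl]-4-oxobutanoate | CC(C)(C)OC(=O)C[C@H](C(=O)N1[C@@H](Cc2ccccc2)COC1=O)[C@H](O)c1ccc(OCc2ccccc2)c(OC)c1 | intermediate
23 | tert-butyl (3S)-3-[(S)-[4-(benzyloxy)-3-methoxyphenyl]{[tert-butyl(dimethyl)silyl]oxy}methyl]-4-[(4S)-4-benzyl-2-oxo-1,3-oxazolidin-3-yl]-4-oxobutanoate | CC(C)(C)OC(=O)C[C@H](C(=O)N1[C@@H](Cc2ccccc2)COC1=O)[C@H](O[Si](C)(C)C(C)(C)C)c1ccc(OCc2ccccc2)c(OC)c1 | intermediate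
24 | tert-butyl (3R,4S)-4-[4-(benzyloxy)-3-methoxyphenyl]-4-{[tert-butyl(dimethyl)silyl]oxy}-3-(hydroxymethyl)butanoate | CC(C)(C)OC(=O)C[C@H](CO)[C@H](O[Si](C)(C)C(C)(C)C)c1ccc(OCc2ccccc2)c(OC)c1 | intermediate
25 | (4R)-4-[(S)-[4-(benzyloxy)-3-methoxyphenyl]{[tert-butyl(dimethyl)silyl]oxy}methyl]oxolan-2-one | O=C1C[C@H](CO1)[C@H](O[Si](C)(C)C(C)(C)C)c1ccc(OCc2ccccc2)c(OC)c1 | intermediate
26 | (3S,4R)-3-[(S)-{4-(benzyloxy)-3-[2,3-bis(benzyloxy)-5-bromophenyl]-5-methoxyphenyl}(hydroxy)methyl]-4-[(S)-[4-(benzyloxy)-3-methoxyphenyl]{[tert-butyl(dimethyl)silyl]oxy}methyl]oxolan-2-one | O=C1OC[C@H]([C@H](O[Si](C)(C)C(C)(C)C)c2ccc(OCc3ccccc3)c(OC)c2)[C@H]1[C@H](O)c1cc(OC)c(OCc2ccccc2)c(-c2cc(Br)cc(OCc3ccccc3)c2OCc2ccccc2)c1 | intermediate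
27 | (2R,3R)-2-[(S)-[4-(benzyloxy)-3-methoxyphenyl]{[tert-butyl(dimethyl)silyl]oxy}methyl]-3-[(S)-{4-(benzyloxy)-3-[2,3-bis(benzyloxy)-5-bromophenyl]-5-methoxyphenyl}(hydroxy)methyl]butane-1,4-diol | OC[C@H]([C@H](O[Si](C)(C)C(C)(C)C)c1ccc(OCc2ccccc2)c(OC)c1)[C@H](CO)[C@H](O)c1cc(OC)c(OCc2ccccc2)c(-c2cc(Br)cc(OCc3ccccc3)c2OCc2ccccc2)c1 | intermediate
28 | (2R,3R)-2-[(S)-[4-(benzyloxy)-3-methoxyphenyl](hydroxy)methyl]-3-[(S)-{4-(benzyloxy)-3-[2,3-bis(benzyloxy)-5-bromophenyl]-5-methoxyphenyl}(hydroxy)methyl]butane-1,4-diol | OC[C@H]([C@H](O)c1ccc(OCc2ccccc2)c(OC)c1)[C@H](CO)[C@H](O)c1cc(OC)c(OCc2ccccc2)c(-c2cc(Br)cc(OCc3ccccc3)c2OCc2ccccc2)c1 | intermediate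
29 | (2R,3R)-2-[(S)-[4-(benzyloxy)-3-methoxyphenyl](hydroxy)methyl]-3-[(S)-{4-(benzyloxy)-3-[2,3-bis(benzyloxy)-5-bromophenyl]-5-methoxyphenyl}(hydroxy)methyl]butane-1,4-diyl dimethanesulfonate | CS(=O)(=O)OC[C@H]([C@H](O)c1ccc(OCc2ccccc2)c(OC)c1)[C@H](COS(C)(=O)=O)[C@H](O)c1cc(OC)c(OCc2ccccc2)c(-c2cc(Br)cc(OCc3ccccc3)c2OCc2ccccc2)c1 | intermediate
30 | (1S,3aR,4S,6aR)-1-{4-(benzyloxy)-3-[2,3-bis(benzyloxy)-5-bromophenyl]-5-methoxyphenyl}-4-[4-(benzyloxy)-3-methoxyphenyl]tetrahydro-1H,3H-furo[3,4-c]furan | COc1cc([C@H]2OC[C@H]3[C@@H]2CO[C@@H]3c2cc(OC)c(OCc4ccccc4)c(-c3cc(Br)cc(OCc4ccccc4)c3OCc3ccccc3)c2)ccc1OCc1ccccc1 | intermediate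
31 | {3,4-bis(benzyloxy)-5-[2-(benzyloxy)-5-{(1S,3aR,4S,6aR)-4-[4-(benzyloxy)-3-methoxyphenyl]tetrahydro-1H,3H-furo[3,4-c]furan-1-yl}-3-methoxyphenyl]phenyl}boronic acid | COc1cc([C@H]2OC[C@H]3[C@@H]2CO[C@@H]3c2cc(OC)c(OCc4ccccc4)c(-c3cc(B(O)O)cc(OCc4ccccc4)c3OCc3ccccc3)c2)ccc1OCc1ccccc1 | intermediate
32 | 1-(2,4,6-trihydroxyphenyl)ethan-1-one | CC(=O)c1c(O)cc(O)cc1O | starting material
33 | 1-[2,4-bis(benzyloxy)-6-hydroxyphenyl]ethan-1-one | CC(=O)c1c(O)cc(OCc2ccccc2)cc1OCc1ccccc1 | intermediate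
34 | (E)-1-[2,4-bis(benzyloxy)-6-hydroxyphenyl]-3-(dimethylamino)prop-2-en-1-one | CN(C)/C=C/C(=O)c1c(O)cc(OCc2ccccc2)cc1OCc1ccccc1 | intermediate
35 | 5,7-bis(benzyloxy)-4H-chromen-4-one | O=c1ccoc2cc(OCc3ccccc3)cc(OCc3ccccc3)c12 | intermediate
36 | (2S)-5,7-bis(benzyloxy)-2-{3,4-bis(benzyloxy)-5-[2-(benzyloxy)-5-{(1S,3aR,4S,6aR)-4-[4-(benzyloxy)-3-methoxyphenyl]tetrahydro-1H,3H-furo[3,4-c]furan-1-yl}-3-methoxyphenyl]phenyl}-2,3-dihydro-4H-chromen-4-one | COc1cc([C@H]2OC[C@H]3[C@@H]2CO[C@@H]3c2cc(OC)c(OCc4ccccc4)c(-c3cc([C@H]4Oc5cc(OCc6ccccc6)cc(OCc6ccccc6)c5C(=O)C4)cc(OCc4ccccc4)c3OCc3ccccc3)c2)ccc1OCc1ccccc1 | intermediate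
37 | (2S)-4-[(trimethylsilyl)oxy]-2H-chromene form of 36 (C3=C4 silyl enol ether, all other groups as in 36) | COc1cc([C@H]2OC[C@H]3[C@@H]2CO[C@@H]3c2cc(OC)c(OCc4ccccc4)c(-c3cc([C@H]4Oc5cc(OCc6ccccc6)cc(OCc6ccccc6)c5C(O[Si](C)(C)C)=C4)cc(OCc4ccccc4)c3OCc3ccccc3)c2)ccc1OCc1ccccc1 | intermediate
38 | C3–C4 oxirane of 37 (4-trimethylsilyloxy; oxirane oxygen trans to the C2 aryl group) | COc1cc([C@H]2OC[C@H]3[C@@H]2CO[C@@H]3c2cc(OC)c(OCc4ccccc4)c(-c3cc([C@H]4Oc5cc(OCc6ccccc6)cc(OCc6ccccc6)c5[C@]6(O[Si](C)(C)C)O[C@H]46)cc(OCc4ccccc4)c3OCc3ccccc3)c2)ccc1OCc1ccccc1 | intermediate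
39 | (2R,3R)-5,7-bis(benzyloxy)-2-{3,4-bis(benzyloxy)-5-[2-(benzyloxy)-5-{(1S,3aR,4S,6aR)-4-[4-(benzyloxy)-3-methoxyphenyl]tetrahydro-1H,3H-furo[3,4-c]furan-1-yl}-3-methoxyphenyl]phenyl}-3-hydroxy-2,3-dihydro-4H-chromen-4-one | COc1cc([C@H]2OC[C@H]3[C@@H]2CO[C@@H]3c2cc(OC)c(OCc4ccccc4)c(-c3cc([C@H]4Oc5cc(OCc6ccccc6)cc(OCc6ccccc6)c5C(=O)[C@@H]4O)cc(OCc4ccccc4)c3OCc3ccccc3)c2)ccc1OCc1ccccc1 | intermediate
40 | (2R,3R)-2-{3,4-dihydroxy-5-[2-hydroxy-5-{(1S,3aR,4S,6aR)-4-(4-hydroxy-3-methoxyphenyl)tetrahydro-1H,3H-furo[3,4-c]furan-1-yl}-3-methoxyphenyl]phenyl}-3,5,7-trihydroxy-2,3-dihydro-4H-chromen-4-one | COc1cc([C@H]2OC[C@H]3[C@@H]2CO[C@@H]3c2cc(OC)c(O)c(-c3cc([C@H]4Oc5cc(O)cc(O)c5C(=O)[C@@H]4O)cc(O)c3O)c2)ccc1O | target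

## Step count and risks

Total step count: 22. Longest linear sequence: 16 (steps 1–9, 14–17, 20–22). Steps 10–13 (lactone 25) and 18–19 (chromone 35) are side branches.

**Step 7.** The cycloaddition may proceed with the reversed orientation, the methylene carbon bonding to C3 under the pull of the 6-ester, or the ketene acetal may oligomerise before it adds to the hindered pyranone. The fallback sets out from 4 and comes back at 14 by a halogen-selective biaryl coupling. The acetyl group of 4 is degraded with NaOBr (dioxane–water, 0 °C) to 2,3-bis(benzyloxy)-5-bromobenzoic acid F1, and decarboxylative iodination (I2, K3PO4, MeCN, 100 °C) gives 1,2-bis(benzyloxy)-5-bromo-3-iodobenzene F2. Commercial methyl 3-bromo-4-hydroxy-5-methoxybenzoate is benzylated (BnBr, K2CO3, DMF) to methyl 4-(benzyloxy)-3-bromo-5-methoxybenzoate F3 and borylated (bis(pinacolato)diboron, PdCl2(dppf), KOAc, dioxane, 85 °C) to methyl 4-(benzyloxy)-3-methoxy-5-(4,4,5,5-tetramethyl-1,3,2-dioxaborolan-2-yl)benzoate F4. Suzuki–Miyaura coupling of F2 with F4 (Pd(PPh3)4, K3PO4, dioxane–water, 60 °C) should take place at the C–I bond and leave the C–Br bond, giving 14.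

**Step 20.** Aryl transfer to the electron-rich 5,7-dialkoxychromone may be slower than protodeboronation of 31, or the facial control by the ligand may be insufficient. The fallback sets out from 30 (with 33 as the second component) and comes back at 39 through a chalcone epoxide. Bromine–lithium exchange on 30 and trapping with DMF (n-BuLi, THF, −78 °C) gives the benzaldehyde F5 (30 with CHO in place of Br). Compound 33 is protected (MeOCH2Cl, i-Pr2NEt, CH2Cl2) as 1-[2,4-bis(benzyloxy)-6-(methoxymethoxy)phenyl]ethan-1-one F6. Claisen–Schmidt condensation of F5 with F6 (KOH, EtOH–THF, rt) gives the E chalcone F7. Juliá–Colonna epoxidation (poly-L-leucine, urea–H2O2, DBU, THF) is expected to give the (αR,βS) epoxide F8. Brief treatment with dilute methanolic HCl in THF removes the methoxymethyl group and the freed phenol opens the epoxide at the benzylic carbon with inversion, giving 39 directly. The exposure to acid is kept short and cold so that the furofuran is not epimerised.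

**Step 14.** The aldehyde may be attacked on the face that leads to the anti carbinol, so that the syn selectivity is eroded and the epimer would end, after step 16, as the endo-aryl furofuran. The fallback sets out from 26 as the mixture of carbinol epimers and comes back at 26 as the syn epimer. Dess–Martin oxidation (CH2Cl2, rt) gives the 3-aroyl lactone F9, in which the C3 centre settles trans to the C4 substituent. Chelation-controlled reduction with Zn(BH4)2 (Et2O, −20 °C) should deliver hydride to the zinc-bridged keto lactone from the side away from C4 and so give the syn carbinol.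

Further compounds
F1 | step 7 | 2,3-bis(benzyloxy)-5-bromobenzoic acid | OC(=O)c1cc(Br)cc(OCc2ccccc2)c1OCc1ccccc1
F2 | step 7 | 1,2-bis(benzyloxy)-5-bromo-3-iodobenzene | Ic1cc(Br)cc(OCc2ccccc2)c1OCc1ccccc1
F3 | step 7 | methyl 4-(benzyloxy)-3-bromo-5-methoxybenzoate | COC(=O)c1cc(Br)c(OCc2ccccc2)c(OC)c1
F4 | step 7 | methyl 4-(benzyloxy)-3-methoxy-5-(4,4,5,5-tetramethyl-1,3,2-dioxaborolan-2-yl)benzoate | COC(=O)c1cc(OC)c(OCc2ccccc2)c(B2OC(C)(C)C(C)(C)O2)c1
F5 | step 20 | 3,4-bis(benzyloxy)-5-[2-(benzyloxy)-5-{(1S,3aR,4S,6aR)-4-[4-(benzyloxy)-3-methoxyphenyl]tetrahydro-1H,3H-furo[3,4-c]furan-1-yl}-3-methoxyphenyl]benzaldehyde | COc1cc([C@H]2OC[C@H]3[C@@H]2CO[C@@H]3c2cc(OC)c(OCc4ccccc4)c(-c3cc(C=O)cc(OCc4ccccc4)c3OCc3ccccc3)c2)ccc1OCc1ccccc1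
F6 | step 20 | 1-[2,4-bis(benzyloxy)-6-(methoxymethoxy)phenyl]ethan-1-one | CC(=O)c1c(OCOC)cc(OCc2ccccc2)cc1OCc1ccccc1
F7 | step 20 | (E)-1-[2,4-bis(benzyloxy)-6-(methoxymethoxy)phenyl]-3-{3,4-bis(benzyloxy)-5-[2-(benzyloxy)-5-{(1S,3aR,4S,6aR)-4-[4-(benzyloxy)-3-methoxyphenyl]tetrahydro-1H,3H-furo[3,4-c]furan-1-yl}-3-methoxyphenyl]phenyl}prop-2-en-1-one | COc1cc([C@H]2OC[C@H]3[C@@H]2CO[C@@H]3c2cc(OC)c(OCc4ccccc4)c(-c3cc(/C=C/C(=O)c4c(OCOC)cc(OCc5ccccc5)cc4OCc4ccccc4)cc(OCc4ccccc4)c3OCc3ccccc3)c2)ccc1OCc1ccccc1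
F8 | step 20 | (αR,βS)-epoxide of F7: [2,4-bis(benzyloxy)-6-(methoxymethoxy)phenyl][(2R,3S)-3-aryl-oxiran-2-yl]methanone, aryl as in F7 | COc1cc([C@H]2OC[C@H]3[C@@H]2CO[C@@H]3c2cc(OC)c(OCc4ccccc4)c(-c3cc([C@@H]4O[C@H]4C(=O)c4c(OCOC)cc(OCc5ccccc5)cc4OCc4ccccc4)cc(OCc4ccccc4)c3OCc3ccccc3)c2)ccc1OCc1ccccc1
F9 | step 14 | (3S,4R)-3-{4-(benzyloxy)-3-[2,3-bis(benzyloxy)-5-bromophenyl]-5-methoxybenzoyl}-4-[(S)-[4-(benzyloxy)-3-methoxyphenyl]{[tert-butyl(dimethyl)silyl]oxy}methyl]oxolan-2-one | O=C1OC[C@H]([C@H](O[Si](C)(C)C(C)(C)C)c2ccc(OCc3ccccc3)c(OC)c2)[C@H]1C(=O)c1cc(OC)c(OCc2ccccc2)c(-c2cc(Br)cc(OCc3ccccc3)c2OCc2ccccc2)c1
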